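**Remark on the chemistry:** chain atoms are numbered C1–C9 as in the nonenoic acid and furan atoms O1′, C2′–C5′. The facial senses of the two reagent-controlled steps (the α-pinene series in step 2, the Tol-BINAP antipode in step 5) are assigned from the usual preferences of these reagent classes for simple aldehydes and (E)-enoates. Neither depends on the substrate, so the other antipode of the reagent is used if a first run shows the opposite sense.

## Analysis of the target

The target is (3R,5S)-5-[5-(2,5-dihydroxyphenyl)furan-3-yl]-3,8-dimethylnon-7-enoic acid. It is an acyclic C9 acid with a methyl group at C3, a 2,4-disubstituted furan attached through C4′ to C5, a prenyl terminus C6–C7=C8(CH3)2, and a hydroquinone on C2′. The stereocenters C3 and C5 are 1,3-related across the C4 methylene and syn in the extended chain (cis if C2 and C6 were tied into a six-membered ring). No ring and no functional group lies between them, so each needs its own external control element. C5 is the hard one: a tertiary CH carrying a heteroaryl group and two methylene arms (C4, C6) that differ only two atoms further out. The C6 arm must be a linear prenyl group, whereas prenyl nucleophiles bond through their tertiary terminus. The furan needs its aryl group on the α-carbon remote from the chain. The hydroquinone (air oxidation in base), the electron-rich 2-arylfuran (acid, electrophiles, oxidants) and the trisubstituted olefin (acid, hydrogenation, ozone) exclude late hydrogenation, ozonolysis and strong acid. The feature that invites the chosen move is the array C3–C4–C5–C6–C7=C8: with C3 as a carbonyl carbon it is a δ,ε-unsaturated aldehyde with a gem-dimethyl olefin terminus, the product pattern of an oxy-Cope rearrangement of a 1,1-dimethylallyl carbinol.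

## Retrosynthetic reasoning

**Target 14 from 13.** The two phenol O–acyl bonds and the methyl ester C–O bond are cut. Pivalates on the hydroquinone and a methyl ester at C1 fall to the same hydroxide, so one final operation releases all three acidic groups. The free hydroquinone exists only in the last flask.

**13 from 9 and 11.** The C2′–aryl bond is cut. It is the only biaryl bond, and the 3-substituted furan of 9 has two α-C–H bonds that differ sterically. Iridium-catalysed C–H borylation should take the one not flanked by the branched chain, and a Suzuki–Miyaura coupling with 11 should then give the 2,4-pattern without a pre-functionalised furan. Placing this late keeps the arene and its protecting groups out of the strongly basic key step.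

**9 from 8, and 8 from 7.** The C3–CH3 bond is cut (conjugate methylation of enoate 8), then the C2=C3 bond (Wittig olefination of aldehyde 7). C5 is too remote to direct C3, so a chiral copper catalyst must set it; the 3R,5S relationship is reached by choice of ligand antipode. The aldehyde carbon of 7 is C3, so the rearrangement product needs no redox adjustment before chain extension.

**7 from 4 (key disconnection).** The C5–C6 bond is cut and the C3–C8 bond is re-formed in the precursor. Aldehyde 7 is the [3,3] isomer of dienol 4, in which C3 is a carbinol carbon bonded to the quaternary C8 and C6 is a vinyl CH2. Forward, the oxy-Cope rearrangement must form C5–C6, turn the reverse-prenyl unit into the linear prenyl group, unveil the C3 aldehyde, and transfer the C3 carbinol configuration to C5. C5 is thus set with no auxiliary or catalyst acting at C5 itself.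

**4 from 2.** The C3–C8 bond is cut. Addition of a chiral prenylborane to the aldehyde of enal 2 uses the natural tertiary-terminus regiochemistry of prenyl nucleophiles, which is exactly what 4 requires. The carbinol center is set by a well-behaved reagent-controlled 1,2-addition.

**2 from 1.** The C4=C5 bond is cut. A two-carbon formyl ylide converts furan-3-carbaldehyde 1 into the (E)-enal; the E geometry is needed because it fixes the furyl group pseudo-equatorial in the rearrangement.

## Alternatives that were turned down

**Alternative 1:** (the textbook route) cuts the C5–C4′ bond. The forward key step is a Hayashi–Miyaura addition ([Rh(acac)(C2H4)2], BINAP) of a 3-furylboron reagent to the enoate terminus of 1-tert-butyl 7-methyl (3R,5E)-3-methylhept-5-enedioate A1, giving diester A2.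
- A1 needs a pool-derived C3 center and two differentiated carboxyl termini, which costs several steps before the key step.
- The C7 ester of A2 must then be reduced to the aldehyde and olefinated with a non-stabilised ylide to make the prenyl group.
- 3-Furylboronic acids protodeboronate under the aqueous basic conditions.
- The key step builds only one bond and one stereocenter and leaves the prenyl problem to oxidation-state manipulation, so the linear sequence is longer.

**Alternative 2:** cuts C5–C6 as an enolate alkylation. The forward key step is an Evans alkylation of (4S)-4-benzyl-3-[2-(furan-3-yl)acetyl]-1,3-oxazolidin-2-one A3 with a prenyl halide, giving A4.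
- C4 arrives at the carboxyl oxidation level. It must be reduced, activated and homologated by one carbon (about four steps) before the C3 aldehyde stage of 7 is reached.
- The auxiliary is stoichiometric and must be attached and removed.
- The α-furyl stereocenter is epimerisable for as long as C4 is a carbonyl carbon.

**Alternative 3:** uses a ring as template. A 3-furyl cuprate is added to (5R)-5-methylcyclohex-2-en-1-one A5 and the ring is then cleaved.
- The cuprate enters anti to the C5 methyl group and gives the trans ketone A6, but the syn C3/C5 relationship of the target corresponds to the cis ring isomer, so the template delivers the wrong diastereomer.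
- The ring carbonyl has no counterpart in the chain: C2 and C6 end at two different carbons (C1 and C7), so the ring must be cut between two nearly identical methylenes.
- A Baeyer–Villiger cleavage would not be regioselective, and peracids or ozone are incompatible with the furan.

Key step: step 3

## Route

**Step 1**
Reactants: 1 furan-3-carbaldehyde
Product: 2 (2E)-3-(furan-3-yl)prop-2-enal
Conditions: Ph3P=CHCHO (0.7 equiv relative to 1), toluene, 80 °C
Reagents that add atoms: (triphenylphosphoranylidene)acetaldehyde, O=CC=P(c1ccccc1)(c1ccccc1)c1ccccc1
Why: Wittig olefination with a formyl-stabilised ylide should give the (E)-enal; the excess of volatile aldehyde 1 limits a second homologation to the dienal.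

**Step 2**
Reactants: 2 (2E)-3-(furan-3-yl)prop-2-enal
Product: 4 (1E,3R)-1-(furan-3-yl)-4,4-dimethylhexa-1,5-dien-3-ol, via borinate ester 3 (not isolated)
Conditions: (−)-Ipc2BH (from (+)-α-pinene, 1.3 equiv), 3-methylbuta-1,2-diene, Et2O, −25 °C; then 2, −78 °C; then 3 M NaOH, 30 % H2O2, 0 → 23 °C
Reagents that add atoms: 3-methylbuta-1,2-diene, CC(C)=C=C (supplies C6–C9 and the 8-methyl group); (−)-diisopinocampheylborane, B([C@@H]1C[C@@H]2C[C@H]([C@H]1C)C2(C)C)[C@@H]1C[C@@H]2C[C@H]([C@H]1C)C2(C)C (supplies the boryl group of 3 only)
Why: Brown-type asymmetric allylboration: hydroboration of the allene gives the B-prenyl borane, which adds through its tertiary terminus in a closed chair transition state, 1,2 only, to give the 1,1-dimethylallyl carbinol; the (+)-α-pinene series is expected to attack the Si face of the aldehyde, which is the (3R) carbinol.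

**Step 3**
Reactants: 4 (1E,3R)-1-(furan-3-yl)-4,4-dimethylhexa-1,5-dien-3-ol
Product: 7 (3R)-3-(furan-3-yl)-6-methylhept-5-enal, via potassium alkoxide 5 (not isolated), via potassium enolate 6 (not isolated)
Conditions: KH (1.5 equiv), 18-crown-6 (1.5 equiv), THF, 0 → 23 °C; then sat. aq NH4Cl, −78 °C
Reagents that add atoms: none
Why: Deprotonation gives alkoxide 5, whose oxido group accelerates a [3,3] shift (anionic oxy-Cope rearrangement): the C3–C8 bond between the carbinol carbon and the quaternary carbon breaks while C5–C6 forms between the furyl-bearing olefin terminus and the vinyl CH2, giving enolate 6 with the olefin moved to C7=C8. The closest known reaction type is the conjugate prenylation of enals and enones by 1,2-addition of a prenyl metal followed by anionic oxy-Cope rearrangement of the 1,1-dimethylallyl carbinol. No ring is closed; the six-membered array exists only in the chair transition state. The new stereocenter C5 is controlled by the carbinol configuration of 4 (1,3-chirality transfer): with the E olefin holding the furyl group pseudo-equatorial and the crown-complexed oxido group pseudo-equatorial, the (3R) carbinol delivers C6 to the face of C5 that gives (R)-7, which is 5S in the target. The step needs chair over boat, oxido pseudo-equatorial over pseudo-axial, and a concerted path over fragmentation into enal and prenyl anion. The fixed E geometry, the bulk of the K(18-crown-6) ion pair and the low temperature allowed by the weak, fully substituted C3–C8 bond should secure this. Cold protonation of 6 avoids aldol self-condensation, and C5, being β to the aldehyde, cannot epimerise.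

**Step 4**
Reactants: 7 (3R)-3-(furan-3-yl)-6-methylhept-5-enal
Product: 8 methyl (2E,5S)-5-(furan-3-yl)-8-methylnona-2,7-dienoate
Conditions: Ph3P=CHCO2Me (1.3 equiv), CH2Cl2, 23 °C
Reagents that add atoms: methyl (triphenylphosphoranylidene)acetate, COC(=O)C=P(c1ccccc1)(c1ccccc1)c1ccccc1
Why: Wittig olefination with an ester-stabilised ylide should give the (E)-enoate under neutral conditions; the descriptor at C5 changes from R to S only because the priorities of the two arms change.

**Step 5**
Reactants: 8 methyl (2E,5S)-5-(furan-3-yl)-8-methylnona-2,7-dienoate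
Product: 9 methyl (3R,5S)-5-(furan-3-yl)-3,8-dimethylnon-7-enoate
Conditions: MeMgBr (5 equiv), CuI (2 mol %), (R)-Tol-BINAP (3 mol %), t-BuOMe, −20 °C; then MeOH, sat. aq NH4Cl
Reagents that add atoms: methylmagnesium bromide, C[Mg]Br
Why: Copper-catalysed asymmetric conjugate addition of a methyl Grignard reagent to an (E)-β-alkyl enoate, as used for 1,3-dimethyl (deoxypropionate) arrays; the chiral copper–bisphosphine complex, not the remote C5 center, is expected to deliver methyl to the Re face of C3 (3R), and the bulk ether at low temperature suppresses 1,2-addition.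

**Step 6**
Reactants: 10 2-bromobenzene-1,4-diol
Product: 11 2-bromo-1,4-phenylene bis(2,2-dimethylpropanoate)
Conditions: PivCl (2.4 equiv), pyridine, DMAP (5 mol %), CH2Cl2, 0 → 23 °C
Reagents that add atoms: pivaloyl chloride, CC(C)(C)C(Cl)=O
Why: Acylation of both phenols removes the oxidisable hydroquinone and gives esters that survive mild Suzuki–Miyaura conditions and fall to hydroxide in the last step.

**Step 7**
Reactants: 9 methyl (3R,5S)-5-(furan-3-yl)-3,8-dimethylnon-7-enoate; 11 2-bromo-1,4-phenylene bis(2,2-dimethylpropanoate)
Product: 13 methyl (3R,5S)-5-{5-[2,5-bis(2,2-dimethylpropanoyloxy)phenyl]furan-3-yl}-3,8-dimethylnon-7-enoate, via furyl boronate 12 (not isolated)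
Conditions: [Ir(OMe)(cod)]2 (1.5 mol %), 4,4′-di-tert-butyl-2,2′-bipyridine (3 mol %), B2pin2 (0.55 equiv), THF, 25 °C; then 11 (1.1 equiv), Pd(OAc)2 (3 mol %), SPhos (6 mol %), aq K3PO4, 40 °C
Reagents that add atoms: bis(pinacolato)diboron, CC1(C)OB(OC1(C)C)B1OC(C)(C)C(C)(C)O1 (supplies the boryl group of 12 only; the aryl group of 13 comes from 11)
Why: Iridium-catalysed C–H borylation of a 3-substituted furan is sterically controlled and should take the α-C–H not flanked by the branched chain (C2′ of the target); the sensitive 2-furyl boronate is used at once in a Suzuki–Miyaura coupling under mild base so that the pivalates and the methyl ester survive.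

**Step 8**
Reactants: 13 methyl (3R,5S)-5-{5-[2,5-bis(2,2-dimethylpropanoyloxy)phenyl]furan-3-yl}-3,8-dimethylnon-7-enoate
Product: 14 (3R,5S)-5-[5-(2,5-dihydroxyphenyl)furan-3-yl]-3,8-dimethylnon-7-enoic acid
Conditions: LiOH·H2O (10 equiv), degassed THF/MeOH/H2O, Ar, 40 °C; then degassed 1 M HCl to pH 3, 0 °C, trace Na2S2O4
Reagents that add atoms: lithium hydroxide, [Li+].[OH-] (its oxygen becomes the hydroxyl oxygen of the carboxyl group)
Why: Saponification cleaves the methyl ester and both aryl pivalates in one operation; neither stereocenter is acidic, and exclusion of air with a reducing acidic work-up protects the hydroquinone.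

## Compound list

1 | furan-3-carbaldehyde | O=Cc1ccoc1 | starting material
2 | (2E)-3-(furan-3-yl)prop-2-enal | O=C/C=C/c1ccoc1 | intermediate
3 | (1E,3R)-1-(furan-3-yl)-4,4-dimethylhexa-1,5-dien-3-yl diisopinocampheylborinate | C=CC(C)(C)[C@H](OB([C@@H]1C[C@@H]2C[C@H]([C@H]1C)C2(C)C)[C@@H]1C[C@@H]2C[C@H]([C@H]1C)C2(C)C)/C=C/c1ccoc1 | intermediate
4 | (1E,3R)-1-(furan-3-yl)-4,4-dimethylhexa-1,5-dien-3-ol | C=CC(C)(C)[C@H](O)/C=C/c1ccoc1 | intermediate
5 | potassium (1E,3R)-1-(furan-3-yl)-4,4-dimethylhexa-1,5-dien-3-olate | C=CC(C)(C)[C@H]([O-])/C=C/c1ccoc1.[K+] | intermediate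
6 | potassium (1E,3R)-3-(furan-3-yl)-6-methylhepta-1,5-dien-1-olate | [K+].[O-]/C=C/[C@@H](CC=C(C)C)c1ccoc1 | intermediate
7 | (3R)-3-(furan-3-yl)-6-methylhept-5-enal | O=CC[C@@H](CC=C(C)C)c1ccoc1 | intermediate
8 | methyl (2E,5S)-5-(furan-3-yl)-8-methylnona-2,7-dienoate | COC(=O)/C=C/C[C@@H](CC=C(C)C)c1ccoc1 | intermediate
9 | methyl (3R,5S)-5-(furan-3-yl)-3,8-dimethylnon-7-enoate | COC(=O)C[C@H](C)C[C@@H](CC=C(C)C)c1ccoc1 | intermediate
10 | 2-bromobenzene-1,4-diol | Oc1ccc(O)c(Br)c1 | starting material
11 | 2-bromo-1,4-phenylene bis(2,2-dimethylpropanoate) | CC(C)(C)C(=O)Oc1ccc(OC(=O)C(C)(C)C)c(Br)c1 | intermediate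
12 | methyl (3R,5S)-3,8-dimethyl-5-[5-(4,4,5,5-tetramethyl-1,3,2-dioxaborolan-2-yl)furan-3-yl]non-7-enoate | COC(=O)C[C@H](C)C[C@@H](CC=C(C)C)c1coc(B2OC(C)(C)C(C)(C)O2)c1 | intermediate
13 | methyl (3R,5S)-5-{5-[2,5-bis(2,2-dimethylpropanoyloxy)phenyl]furan-3-yl}-3,8-dimethylnon-7-enoate | COC(=O)C[C@H](C)C[C@@H](CC=C(C)C)c1coc(-c2cc(OC(=O)C(C)(C)C)ccc2OC(=O)C(C)(C)C)c1 | intermediate
14 | (3R,5S)-5-[5-(2,5-dihydroxyphenyl)furan-3-yl]-3,8-dimethylnon-7-enoic acid | CC(C)=CC[C@H](C[C@@H](C)CC(=O)O)c1coc(-c2cc(O)ccc2O)c1 | target

## Step count and risk

Total step count: 8. Longest linear sequence: 7 (steps 1, 2, 3, 4, 5, 7, 8).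

**Step 3 (key step).** The most likely failure is erosion of the 1,3-chirality transfer. It can arise from a competing chair with the oxido group pseudo-axial, from a boat, or from fragmentation of the alkoxide into enal and prenyl anion followed by non-stereospecific recombination. Any of these lowers the configurational purity at C5 and shows up later as the C5 epimer of 9. Aldol condensation of the product enolate during the quench is a second risk.

Fallback: it sets out from compound 2 and comes back at compound 7, and sets C5 by iminium catalysis instead of rearrangement.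
- Compound 2 takes up dimethyl malonate under catalysis by a diarylprolinol silyl ether (the antipode that gives the S adduct) to give dimethyl 2-[(1S)-1-(furan-3-yl)-3-oxopropyl]propanedioate F1.
- NaBH4 reduction and acid-induced lactonisation give methyl (3S,4S)-4-(furan-3-yl)-2-oxooxane-3-carboxylate F2.
- Krapcho demethoxycarbonylation (LiCl, wet DMSO, 130 °C) gives (4S)-4-(furan-3-yl)oxan-2-one F3.
- i-Bu2AlH at −78 °C gives the lactol (4S)-4-(furan-3-yl)oxan-2-ol F4.
- Wittig olefination with isopropylidenetriphenylphosphorane opens it to (3R)-3-(furan-3-yl)-6-methylhept-5-en-1-ol F5.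
- Dess–Martin oxidation returns 7.

**Step 2.** The most likely failure is insufficient facial selectivity of the prenyl transfer to the conjugated aldehyde, or an absolute sense opposite to the one assumed. Either would pass through step 3 into the wrong configuration at C5. Fallback: it sets out from compound 2 and comes back at compound 4. An iridium-catalysed transfer-hydrogenative reverse prenylation ([Ir(cod)Cl]2, a SEGPHOS antipode, 4-cyano-3-nitrobenzoic acid, Cs2CO3, 2-propanol, 3-methylbuta-1,2-diene, THF, 60 °C) forms the same C3–C8 bond through an iridium allyl species instead of a borane. No new compound arises (F0).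

**Step 5.** The most likely failures are competing 1,2-addition of the Grignard reagent to the ester, and incomplete or mis-assigned facial control by the catalyst, which would give the C3 epimer. Fallback: it sets out from compound 7 and comes back at compound 9, replacing catalyst control by auxiliary control.
- Horner–Wadsworth–Emmons reaction of 7 with diethyl {2-oxo-2-[(4S)-2-oxo-4-phenyl-1,3-oxazolidin-3-yl]ethyl}phosphonate (LiCl, i-Pr2NEt, MeCN) gives (4S)-3-[(2E,5S)-5-(furan-3-yl)-8-methylnona-2,7-dienoyl]-4-phenyl-1,3-oxazolidin-2-one F6.
- MeMgBr with CuBr·SMe2 (THF, −40 °C) adds to the chelated s-cis enoyl imide anti to the phenyl group, giving (4S)-3-[(3R,5S)-5-(furan-3-yl)-3,8-dimethylnon-7-enoyl]-4-phenyl-1,3-oxazolidin-2-one F7.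
- NaOMe in MeOH at 0 °C gives 9.

**Step 7.** The most likely failures are borylation at the α-carbon next to the chain or at both α-carbons, and protodeboronation of the 2-furyl boronate before it couples. Fallback: it sets out from compound 9 and comes back at compound 13, using deprotonative metalation instead of C–H borylation. TMPZnCl·LiCl (THF, 25 °C) zincates the less hindered α-position without touching the ester to give chloro{4-[(3R,5S)-1-methoxy-3,8-dimethyl-1-oxonon-7-en-5-yl]furan-2-yl}zinc F8, which undergoes Negishi coupling with 11 (Pd(OAc)2, SPhos, THF, 40 °C).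

**Step 8.** The most likely failures are air oxidation of the hydroquinone di-anion to the quinone during the basic hydrolysis, and slow cleavage of the hindered pivalate next to the furan. Fallback: it sets out from compound 13 and comes back at compound 14, going through the quinone on purpose. After hydrolysis the crude acid is oxidised completely with Ag2O in Et2O to (3R,5S)-5-[5-(3,6-dioxocyclohexa-1,4-dien-1-yl)furan-3-yl]-3,8-dimethylnon-7-enoic acid F9, which is purified and then reduced to 14 with aqueous Na2S2O4 in EtOAc under argon.

## Further compounds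

F1 | step 3 | dimethyl 2-[(1S)-1-(furan-3-yl)-3-oxopropyl]propanedioate | COC(=O)C(C(=O)OC)[C@H](CC=O)c1ccoc1
F2 | step 3 | methyl (3S,4S)-4-(furan-3-yl)-2-oxooxane-3-carboxylate | COC(=O)[C@H]1C(=O)OCC[C@@H]1c1ccoc1
F3 | step 3 | (4S)-4-(furan-3-yl)oxan-2-one | O=C1C[C@@H](c2ccoc2)CCO1
F4 | step 3 | (4S)-4-(furan-3-yl)oxan-2-ol (anomeric mixture) | OC1C[C@@H](c2ccoc2)CCO1
F5 | step 3 | (3R)-3-(furan-3-yl)-6-methylhept-5-en-1-ol | OCC[C@@H](CC=C(C)C)c1ccoc1
F0 | step 2 | none | none
F6 | step 5 | (4S)-3-[(2E,5S)-5-(furan-3-yl)-8-methylnona-2,7-dienoyl]-4-phenyl-1,3-oxazolidin-2-one | O=C(/C=C/C[C@@H](CC=C(C)C)c1ccoc1)N1C(=O)OC[C@@H]1c1ccccc1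
F7 | step 5 | (4S)-3-[(3R,5S)-5-(furan-3-yl)-3,8-dimethylnon-7-enoyl]-4-phenyl-1,3-oxazolidin-2-one | O=C(C[C@H](C)C[C@@H](CC=C(C)C)c1ccoc1)N1C(=O)OC[C@@H]1c1ccccc1
F8 | step 7 | chloro{4-[(3R,5S)-1-methoxy-3,8-dimethyl-1-oxonon-7-en-5-yl]furan-2-yl}zinc | COC(=O)C[C@H](C)C[C@@H](CC=C(C)C)c1coc([Zn]Cl)c1
F9 | step 8 | (3R,5S)-5-[5-(3,6-dioxocyclohexa-1,4-dien-1-yl)furan-3-yl]-3,8-dimethylnon-7-enoic acid | CC(C)=CC[C@H](C[C@@H](C)CC(=O)O)c1coc(C2=CC(=O)C=CC2=O)c1
A1 | alternative 1 | 1-tert-butyl 7-methyl (3R,5E)-3-methylhept-5-enedioate | COC(=O)/C=C/C[C@@H](C)CC(=O)OC(C)(C)C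
A2 | alternative 1 | 1-tert-butyl 7-methyl (3R,5S)-5-(furan-3-yl)-3-methylheptanedioate | COC(=O)C[C@H](C[C@@H](C)CC(=O)OC(C)(C)C)c1ccoc1
A3 | alternative 2 | (4S)-4-benzyl-3-[2-(furan-3-yl)acetyl]-1,3-oxazolidin-2-one | O=C(Cc1ccoc1)N1C(=O)OC[C@@H]1Cc1ccccc1
A4 | alternative 2 | (4S)-4-benzyl-3-[(2S)-2-(furan-3-yl)-5-methylhex-4-enoyl]-1,3-oxazolidin-2-one | O=C([C@@H](CC=C(C)C)c1ccoc1)N1C(=O)OC[C@@H]1Cc1ccccc1
A5 | alternative 3 | (5R)-5-methylcyclohex-2-en-1-one | C[C@@H]1CC=CC(=O)C1
A6 | alternative 3 | (3R,5R)-3-(furan-3-yl)-5-methylcyclohexan-1-one | C[C@@H]1C[C@@H](c2ccoc2)CC(=O)C1
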